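The readings are calculated from invented constants; scatter was added.

Tuesday's fed run held a puzzle that I had to clear before I could compare the fed south flask with south-east, where everything goes in at the start.

all flasks: free catalyst 10 µM; added ligand 36 µM
- Sunday's: starting material 20 mM (fed, over 80 min); partner 54 mM; protic impurity 20 mM; run made earlier
- Thursday's: starting material 20 mM (fed, over 80 min); partner 120 mM; protic impurity 20 mM; run made earlier
- Tuesday's: starting material 20 mM (fed, over 80 min); partner 80 mM; protic impurity 10 mM; run made earlier
- south-east: starting material 20 mM; partner 80.0 mM; protic impurity 20.0 mM; everything together at the start; time 80 min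
- south: starting material 20 mM (fed, over 80 min); partner 80.0 mM; protic impurity 20.0 mM; time 80 min

| run | time / min | target / % | starting material / % |
|---|---|---|---|
| Sunday's | 12.0 | 1.3 | 13.9 |
| Sunday's | 25.0 | 3.7 | 27.9 |
| Sunday's | 40.0 | 5.3 | 44.5 |
| Sunday's | 50.0 | 7.1 | 53.9 |
| Thursday's | 4.00 | 0.5 | 5.3 |
| Thursday's | 8.00 | 0.1 | 10.9 |
| Thursday's | 20.0 | 2.7 | 21.7 |
| Thursday's | 50.0 | 12.4 | 50.0 |
| Tuesday's | 6.00 | 0.3 | 4.2 |
| Tuesday's | 15.0 | 1.8 | 18.2 |
| Tuesday's | 30.0 | 5.4 | 33.2 |
| Tuesday's | 50.0 | 10.7 | 53.6 |

(scatter of a reading: 1 percentage point)

- percentages count the whole charge, also what has not yet gone in

- which of the two ends with the higher amount of target, in percent of the starting material charged ("neither" if they lie within 2 percentage points) (south-east / south / neither)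
- target at the end, in percent of the starting material charged, south-east
- target at the end, in percent of the starting material charged, south

I measured speed as pace, the target a flask makes in 80 min at its current rate. Between 6.00 min and 30.0 min, Tuesday's pace read 17.0%, with about 18.7% starting material present. Between 30.0 min and 50.0 min it read 21.2%, with about 43.4% present. So the starting material read 2.32-fold higher while the pace read only 1.25-fold higher, which is not what a proportional rate gives. I read this as saturation kinetics, where pace equals a ceiling times [starting material]/(level + [starting material]). The two readings give, with much scatter, a saturation level of 9.99% of the charge, the amount at which the pace stands midway to a ceiling of 26.1%.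

I guessed that the impurity spoils partner mole for mole, so I counted 60.0 mM of usable partner. Interpolating between Sunday's and Tuesday's readings at 50.0 min gave an estimate of 9.70% target for south, and I scaled the ceiling to 23.6% by the same ratio. Then I froze the starting material. With south-east frozen at its full charge, I reckoned an end near 21.5%. With south frozen at Tuesday's 53.6% for the last 30.0 min, I reckoned an end near 17.2%. So I put south-east higher than south, by 4.3 percentage points against a margin of 2 points.

The forecast chose south-east, with 24% for south-east and 19% for south: “Batch wins modestly, assuming no side reaction appears at higher concentration”. The flask gave 25.2% in south-east and 18.1% in south.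

    starting material + free catalyst ⇌ catalyst intermediate A (K = 630 /M, k = 51.6 /M/s)
    catalyst intermediate B → free catalyst + target (k = 0.516 /s)
    partner + protic impurity → quenched reagent (k = 0.0115 /M/s)
    free catalyst + added ligand ⇌ idle complex, settled at all times (K = 11300 /M)
    target → over-reaction product (k = 2.18 × 10⁻⁷ /s)
    partner + catalyst intermediate A ⇌ catalyst intermediate B (K = 7.60 /M, k = 13.1 /M/s)

For a flask charged at the start, with the ceiling and the saturation level held fixed, I reckoned the reach, ceiling times time, that a given target costs: the target plus the saturation level times the natural logarithm of charge over starting material left. South-east's result costs 28.1%, against my ceiling of 23.6%. The neighbour of south-east with 0.040 mM free catalyst has 4.00 times the catalyst, so I scaled the reach to 94.6%. Its target of 80.9% costs 97.4%.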